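**Plan**

- Retrosynthesis: the 1,3-diketone is taken back to a β-silyloxy ketone. Ring B is then cut at C1'–C2' and C5'–C6' into a 2-prenyl-1-methoxy-3-silyloxybutadiene and a terminal ynone that carries ring A. The ynone is cut at its C(=O)–C≡C bond and at the CH2–CH(O) aldol bond, and the ring A prenyl group goes back to an aryl 1,1-dimethylallyl ether.
- Enabling feature: ring B is a benzene with the acyl carbon at C1', the prenyl group at C3', the oxygen at C4' (para to the acyl carbon) and CH at C2', C5' and C6'. A 2-substituted 1-methoxy-3-silyloxydiene writes exactly this pattern onto a terminal ynone once methanol is lost.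
- Forward order: the diene is made from 6-methylhept-5-en-2-one. Ring A comes from 2,4-dihydroxybenzaldehyde by O-alkylation, semihydrogenation, Claisen rearrangement, silylation and methylation. The chain is extended by an aldol addition, O-silylation and an ethynyl Grignard addition. Ring B is then built on the chain, followed by triethylsilyl removal, oxidation and desilylation.
- Stereochemistry: the target has no stereocentre. The carbinol carbon is carried as a racemate and removed by oxidation. The only geometric requirement is the E enol ether of the diene, which is the thermodynamic isomer of its enone precursor.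

Key step: step 12

Remark: the 1,3-diketones are drawn in the diketo form of their freely equilibrating enols, and every compound with a carbinol or other sp3 stereocentre is racemic or a diastereomer mixture.

**Route**

Step 1
Reactants: 1 6-methylhept-5-en-2-one
Product: 2 3-(dimethoxymethyl)-6-methylhept-5-en-2-one (racemic)
Conditions: HC(OMe)3, BF3·OEt2, CH2Cl2, −30 to 0 °C; then 1, iPr2NEt, −78 °C
Reagents that add atoms: trimethyl orthoformate, COC(OC)OC
Why: Dialkoxymethylation of a ketone with a preformed dialkoxycarbenium tetrafluoroborate and a hindered amine is known to go through the more substituted enol, so the C–C bond should form at C3 and not at the methyl group; the new C3 centre is racemic and is destroyed in step 2.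

Step 2
Reactants: 2 3-(dimethoxymethyl)-6-methylhept-5-en-2-one
Product: 3 (E)-3-(methoxymethylidene)-6-methylhept-5-en-2-one
Conditions: PPTS (cat.), toluene, 100 °C, 5 Å molecular sieves
Reagents that add atoms: none
Why: Acid-catalysed β-elimination of methanol from a β-keto acetal gives the vinylogous ester, and equilibration should favour the E isomer with the methoxy group anti to the acetyl group, as in the known 3-methyl homologue.

Step 3
Reactants: 3 (E)-3-(methoxymethylidene)-6-methylhept-5-en-2-one
Product: 4 (E)-1-methoxy-2-(3-methylbut-2-en-1-yl)-3-(tert-butyldimethylsilyloxy)buta-1,3-diene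
Conditions: TBSOTf, Et3N, Et2O, 0 °C to rt
Reagents that add atoms: tert-butyldimethylsilyl trifluoromethanesulfonate, CC(C)(C)[Si](C)(C)OS(=O)(=O)C(F)(F)F
Why: Silyl enol ether formation by soft enolization can only involve the methyl group, since C3 bears no hydrogen, and is the standard entry to 1-methoxy-3-silyloxydienes of the Danishefsky type.

Step 4
Reactants: 5 2,4-dihydroxybenzaldehyde; 6 3-chloro-3-methylbut-1-yne
Product: 7 2-hydroxy-4-[(2-methylbut-3-yn-2-yl)oxy]benzaldehyde
Conditions: K2CO3, KI, CuI (cat.), acetone, 55 °C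
Reagents that add atoms: none
Why: Copper-assisted Williamson-type O-alkylation with a tertiary propargylic chloride should occur at the 4-hydroxyl, because the 2-hydroxyl is held in a hydrogen bond to the aldehyde.

Step 5
Reactants: 7 2-hydroxy-4-[(2-methylbut-3-yn-2-yl)oxy]benzaldehyde
Product: 8 2-hydroxy-4-[(2-methylbut-3-en-2-yl)oxy]benzaldehyde
Conditions: H2 (1 atm), Pd/CaCO3 poisoned with Pb(OAc)2, quinoline, EtOAc, rt
Reagents that add atoms: none
Why: Lindlar semihydrogenation should stop at the terminal alkene and leave the aldehyde and the aryl ether untouched.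

Step 6
Reactants: 8 2-hydroxy-4-[(2-methylbut-3-en-2-yl)oxy]benzaldehyde
Product: 9 2,4-dihydroxy-3-(3-methylbut-2-en-1-yl)benzaldehyde
Conditions: N,N-diethylaniline, 130 °C
Reagents that add atoms: none
Why: Aromatic Claisen rearrangement of the 1,1-dimethylallyl ether delivers a normal prenyl group to an ortho carbon, and the hydrogen-bonded 2-hydroxybenzaldehyde unit fixes C3–C4 double-bond character so that C3 rather than C5 should be attacked.

Step 7
Reactants: 9 2,4-dihydroxy-3-(3-methylbut-2-en-1-yl)benzaldehyde
Product: 10 4-(tert-butyldimethylsilyloxy)-2-hydroxy-3-(3-methylbut-2-en-1-yl)benzaldehyde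
Conditions: TBSCl, imidazole, CH2Cl2, 0 °C
Reagents that add atoms: tert-butyldimethylsilyl chloride, CC(C)(C)[Si](C)(C)Cl
Why: O-Silylation of a phenol should take the free 4-hydroxyl, while the chelated 2-hydroxyl, flanked by the aldehyde and the prenyl group, stays free.

Step 8
Reactants: 10 4-(tert-butyldimethylsilyloxy)-2-hydroxy-3-(3-methylbut-2-en-1-yl)benzaldehyde
Product: 11 4-(tert-butyldimethylsilyloxy)-2-methoxy-3-(3-methylbut-2-en-1-yl)benzaldehyde
Conditions: MeOH, PPh3, DIAD, THF, 0 °C to rt
Reagents that add atoms: methanol, CO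
Why: Mitsunobu etherification methylates the acidic chelated phenol under neutral conditions, which avoids carbonate bases that could cleave the aryl silyl ether para to the aldehyde.

Step 9
Reactants: 11 4-(tert-butyldimethylsilyloxy)-2-methoxy-3-(3-methylbut-2-en-1-yl)benzaldehyde; 12 N-methoxy-N-methylacetamide
Product: 14 racemic 3-[4-(tert-butyldimethylsilyloxy)-2-methoxy-3-(3-methylbut-2-en-1-yl)phenyl]-3-hydroxy-N-methoxy-N-methylpropanamide, via lithium enolate of the amide 13 (not isolated)
Conditions: 12, LiN(iPr)2, THF, −78 °C; then 11, −78 °C; aq. NH4Cl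
Reagents that add atoms: none
Why: Aldol addition of the preformed lithium enolate of the Weinreb acetamide to a non-enolizable aryl aldehyde; the carbinol centre forms without control (racemic), which is acceptable because it is oxidized in step 14.

Step 10
Reactants: 14 racemic 3-[4-(tert-butyldimethylsilyloxy)-2-methoxy-3-(3-methylbut-2-en-1-yl)phenyl]-3-hydroxy-N-methoxy-N-methylpropanamide
Product: 15 racemic 3-[4-(tert-butyldimethylsilyloxy)-2-methoxy-3-(3-methylbut-2-en-1-yl)phenyl]-N-methoxy-N-methyl-3-(triethylsilyloxy)propanamide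
Conditions: TESCl, imidazole, DMF, 0 °C to rt
Reagents that add atoms: chlorotriethylsilane, CC[Si](Cl)(CC)CC
Why: Standard O-silylation of a secondary alcohol blocks retro-aldol and elimination pathways and masks the future carbonyl at the alcohol oxidation level.

Step 11
Reactants: 15 racemic 3-[4-(tert-butyldimethylsilyloxy)-2-methoxy-3-(3-methylbut-2-en-1-yl)phenyl]-N-methoxy-N-methyl-3-(triethylsilyloxy)propanamide
Product: 17 racemic 5-[4-(tert-butyldimethylsilyloxy)-2-methoxy-3-(3-methylbut-2-en-1-yl)phenyl]-5-(triethylsilyloxy)pent-1-yn-3-one, via magnesium hemiaminal chelate 16 (not isolated)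
Conditions: HC≡CMgBr, THF, 0 °C to rt; inverse quench into cold aq. NaHSO4
Reagents that add atoms: ethynylmagnesium bromide, C#C[Mg]Br
Why: Weinreb ketone synthesis: the Grignard reagent adds once to give a chelated tetrahedral adduct that collapses to the terminal ynone only on the acidic quench, which also protonates the liberated N,O-dimethylhydroxylamine and so should prevent its conjugate addition.

Step 12
Reactants: 4 (E)-1-methoxy-2-(3-methylbut-2-en-1-yl)-3-(tert-butyldimethylsilyloxy)buta-1,3-diene; 17 racemic 5-[4-(tert-butyldimethylsilyloxy)-2-methoxy-3-(3-methylbut-2-en-1-yl)phenyl]-5-(triethylsilyloxy)pent-1-yn-3-one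
Product: 19 racemic 1-[4-(tert-butyldimethylsilyloxy)-3-(3-methylbut-2-en-1-yl)phenyl]-3-[4-(tert-butyldimethylsilyloxy)-2-methoxy-3-(3-methylbut-2-en-1-yl)phenyl]-3-(triethylsilyloxy)propan-1-one, via methoxycyclohexadiene cycloadduct 18 (not isolated)
Conditions: toluene, 80 °C; then PPTS (cat.), 25 °C
Reagents that add atoms: none
Why: The doubly donor-substituted diene 4 should add to the electron-poor alkyne of 17 in a concerted but asynchronous [4+2] cycloaddition, in which the CH2 terminus (the most nucleophilic carbon) bonds to the terminal alkyne carbon and the methoxy-bearing terminus bonds to the acyl-bearing carbon. The closest known reaction type is the Diels–Alder benzannulation of 1-methoxy-3-silyloxybutadienes with alkynyl ketones, followed by loss of methanol, to give 4-silyloxyaryl ketones. Ring B is closed intermolecularly by forming C5'–C6' and C1'–C2' in one cycloaddition, and the doubly allylic methoxy group and a C5' hydrogen of 18 then leave in a 1,4-elimination that makes the ring aromatic with the silyl enol ether retained as an aryl silyl ether. The methoxy-bearing carbon of 18 is a transient stereocentre that is erased on aromatization, and the carbinol carbon is racemic and spectating, so there is no stereocontrol element to provide. The step needs regioselectivity, secured by the matched polarization of the methoxy and silyloxy donors against the ynone carbonyl, which places the silyl ether para to the ketone and the prenyl group at C3'. It also needs chemoselectivity, secured by the inertness of the two unactivated prenyl alkenes toward the diene.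

Step 13
Reactants: 19 racemic 1-[4-(tert-butyldimethylsilyloxy)-3-(3-methylbut-2-en-1-yl)phenyl]-3-[4-(tert-butyldimethylsilyloxy)-2-methoxy-3-(3-methylbut-2-en-1-yl)phenyl]-3-(triethylsilyloxy)propan-1-one
Product: 20 racemic 1-[4-(tert-butyldimethylsilyloxy)-3-(3-methylbut-2-en-1-yl)phenyl]-3-[4-(tert-butyldimethylsilyloxy)-2-methoxy-3-(3-methylbut-2-en-1-yl)phenyl]-3-hydroxypropan-1-one
Conditions: PPTS (cat.), MeOH/CH2Cl2, 0 °C
Reagents that add atoms: none
Why: Acid-catalysed methanolysis of silyl ethers should cleave the alkyl triethylsilyl ether quickly while the two aryl tert-butyldimethylsilyl ethers, which are stable to mild acid, remain.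

Step 14
Reactants: 20 racemic 1-[4-(tert-butyldimethylsilyloxy)-3-(3-methylbut-2-en-1-yl)phenyl]-3-[4-(tert-butyldimethylsilyloxy)-2-methoxy-3-(3-methylbut-2-en-1-yl)phenyl]-3-hydroxypropan-1-one
Product: 21 1-[4-(tert-butyldimethylsilyloxy)-2-methoxy-3-(3-methylbut-2-en-1-yl)phenyl]-3-[4-(tert-butyldimethylsilyloxy)-3-(3-methylbut-2-en-1-yl)phenyl]propane-1,3-dione
Conditions: Dess–Martin periodinane, NaHCO3, CH2Cl2, 0 °C to rt
Reagents that add atoms: none
Why: Dess–Martin oxidation is the established way from β-hydroxy ketones to 1,3-diketones and should leave the prenyl double bonds and the aryl silyl ethers alone; the racemic centre disappears here.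

Step 15
Reactants: 21 1-[4-(tert-butyldimethylsilyloxy)-2-methoxy-3-(3-methylbut-2-en-1-yl)phenyl]-3-[4-(tert-butyldimethylsilyloxy)-3-(3-methylbut-2-en-1-yl)phenyl]propane-1,3-dione
Product: 22 1-[4-hydroxy-2-methoxy-3-(3-methylbut-2-en-1-yl)phenyl]-3-[4-hydroxy-3-(3-methylbut-2-en-1-yl)phenyl]propane-1,3-dione (CNP0167758.0)
Conditions: Bu4NF, AcOH, THF, 0 °C
Reagents that add atoms: none
Why: Fluoride-mediated desilylation cleaves both aryl silyl ethers, and the acetic acid buffer keeps the phenoxides and the diketone enolate protonated so that retro-Claisen cleavage and cyclization onto the prenyl groups should not occur.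

**Compound list**

1 | 6-methylhept-5-en-2-one | CC(=O)CCC=C(C)C | starting material
2 | 3-(dimethoxymethyl)-6-methylhept-5-en-2-one (racemic) | CC(=O)C(CC=C(C)C)C(OC)OC | intermediate
3 | (E)-3-(methoxymethylidene)-6-methylhept-5-en-2-one | CO/C=C(\CC=C(C)C)C(C)=O | intermediate
4 | (E)-1-methoxy-2-(3-methylbut-2-en-1-yl)-3-(tert-butyldimethylsilyloxy)buta-1,3-diene | CO/C=C(\CC=C(C)C)C(=C)O[Si](C)(C)C(C)(C)C | intermediate
5 | 2,4-dihydroxybenzaldehyde | O=Cc1ccc(O)cc1O | starting material
6 | 3-chloro-3-methylbut-1-yne | C#CC(C)(C)Cl | starting material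
7 | 2-hydroxy-4-[(2-methylbut-3-yn-2-yl)oxy]benzaldehyde | O=Cc1ccc(OC(C)(C)C#C)cc1O | intermediate
8 | 2-hydroxy-4-[(2-methylbut-3-en-2-yl)oxy]benzaldehyde | O=Cc1ccc(OC(C)(C)C=C)cc1O | intermediate
9 | 2,4-dihydroxy-3-(3-methylbut-2-en-1-yl)benzaldehyde | O=Cc1ccc(O)c(CC=C(C)C)c1O | intermediate
10 | 4-(tert-butyldimethylsilyloxy)-2-hydroxy-3-(3-methylbut-2-en-1-yl)benzaldehyde | O=Cc1ccc(O[Si](C)(C)C(C)(C)C)c(CC=C(C)C)c1O | intermediate
11 | 4-(tert-butyldimethylsilyloxy)-2-methoxy-3-(3-methylbut-2-en-1-yl)benzaldehyde | COc1c(C=O)ccc(O[Si](C)(C)C(C)(C)C)c1CC=C(C)C | intermediate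
12 | N-methoxy-N-methylacetamide | CC(=O)N(C)OC | starting material
13 | lithium enolate of N-methoxy-N-methylacetamide (not isolated) | [Li]OC(=C)N(C)OC | intermediate
14 | racemic 3-[4-(tert-butyldimethylsilyloxy)-2-methoxy-3-(3-methylbut-2-en-1-yl)phenyl]-3-hydroxy-N-methoxy-N-methylpropanamide | COc1c(C(O)CC(=O)N(C)OC)ccc(O[Si](C)(C)C(C)(C)C)c1CC=C(C)C | intermediate
15 | racemic 3-[4-(tert-butyldimethylsilyloxy)-2-methoxy-3-(3-methylbut-2-en-1-yl)phenyl]-N-methoxy-N-methyl-3-(triethylsilyloxy)propanamide | COc1c(C(O[Si](CC)(CC)CC)CC(=O)N(C)OC)ccc(O[Si](C)(C)C(C)(C)C)c1CC=C(C)C | intermediate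
16 | magnesium hemiaminal chelate from 15 and ethynylmagnesium bromide (not isolated, diastereomer mixture) | COc1c(C(O[Si](CC)(CC)CC)CC(O[Mg]Br)(C#C)N(C)OC)ccc(O[Si](C)(C)C(C)(C)C)c1CC=C(C)C | intermediate
17 | racemic 5-[4-(tert-butyldimethylsilyloxy)-2-methoxy-3-(3-methylbut-2-en-1-yl)phenyl]-5-(triethylsilyloxy)pent-1-yn-3-one | C#CC(=O)CC(O[Si](CC)(CC)CC)c1ccc(O[Si](C)(C)C(C)(C)C)c(CC=C(C)C)c1OC | intermediate
18 | methoxycyclohexadiene cycloadduct of 4 and 17 (not isolated, diastereomer mixture) | COC1C(CC=C(C)C)=C(O[Si](C)(C)C(C)(C)C)CC=C1C(=O)CC(O[Si](CC)(CC)CC)c1ccc(O[Si](C)(C)C(C)(C)C)c(CC=C(C)C)c1OC | intermediate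
19 | racemic 1-[4-(tert-butyldimethylsilyloxy)-3-(3-methylbut-2-en-1-yl)phenyl]-3-[4-(tert-butyldimethylsilyloxy)-2-methoxy-3-(3-methylbut-2-en-1-yl)phenyl]-3-(triethylsilyloxy)propan-1-one | COc1c(C(O[Si](CC)(CC)CC)CC(=O)c2ccc(O[Si](C)(C)C(C)(C)C)c(CC=C(C)C)c2)ccc(O[Si](C)(C)C(C)(C)C)c1CC=C(C)C | intermediate
20 | racemic 1-[4-(tert-butyldimethylsilyloxy)-3-(3-methylbut-2-en-1-yl)phenyl]-3-[4-(tert-butyldimethylsilyloxy)-2-methoxy-3-(3-methylbut-2-en-1-yl)phenyl]-3-hydroxypropan-1-one | COc1c(C(O)CC(=O)c2ccc(O[Si](C)(C)C(C)(C)C)c(CC=C(C)C)c2)ccc(O[Si](C)(C)C(C)(C)C)c1CC=C(C)C | intermediate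
21 | 1-[4-(tert-butyldimethylsilyloxy)-2-methoxy-3-(3-methylbut-2-en-1-yl)phenyl]-3-[4-(tert-butyldimethylsilyloxy)-3-(3-methylbut-2-en-1-yl)phenyl]propane-1,3-dione | COc1c(C(=O)CC(=O)c2ccc(O[Si](C)(C)C(C)(C)C)c(CC=C(C)C)c2)ccc(O[Si](C)(C)C(C)(C)C)c1CC=C(C)C | intermediate
22 | 1-[4-hydroxy-2-methoxy-3-(3-methylbut-2-en-1-yl)phenyl]-3-[4-hydroxy-3-(3-methylbut-2-en-1-yl)phenyl]propane-1,3-dione | COc1c(C(=O)CC(=O)c2ccc(O)c(CC=C(C)C)c2)ccc(O)c1CC=C(C)C | target

**Summary**

Total step count: 15. Longest linear sequence: 12 steps (steps 4 to 15, from 2,4-dihydroxybenzaldehyde).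

Steps most likely to fail:

1. Step 12. The cycloaddition of the 2-substituted, bulky silyloxy diene may be slow at temperatures the β-silyloxy ketone tolerates. The silyl enol ether of the adduct may hydrolyse before methanol is lost, and silanol may be eliminated from the β-position on prolonged heating. The fallback changes the diene and sets out from 3. Addition–elimination of Me2NH in THF should give (E)-3-[(dimethylamino)methylidene]-6-methylhept-5-en-2-one F1. Deprotonation with KN(SiMe3)2 in THF at −78 °C gives the potassium dienolate F2, and TBSCl converts it into (E)-1-(dimethylamino)-2-(3-methylbut-2-en-1-yl)-3-(tert-butyldimethylsilyloxy)buta-1,3-diene F3. This far more electron-rich 1-amino-3-silyloxydiene should add to ynone 17 at or below room temperature with the same regiochemistry to give the aminocyclohexadiene cycloadduct F4. On silica gel F4 loses dimethylamine and the route is rejoined at 19.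

2. Step 1. The carbenium ion may attack the methyl-side enol, which would give the wrong regioisomer, or be consumed by the trisubstituted alkene. The fallback sets out from 1 and fixes the enol regiochemistry in a separate, equilibrating step. Me3SiCl, NaI and Et3N in MeCN should give mainly the internal enol ether (Z)-trimethyl[(6-methylhepta-2,5-dien-2-yl)oxy]silane F5, whose isomer ratio can be checked before use. A Mukaiyama-type addition of F5 to HC(OMe)3 with catalytic Me3SiOTf in CH2Cl2 at −78 °C then returns to the route at 2.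

3. Step 11. The liberated N,O-dimethylhydroxylamine may add in conjugate fashion to the new terminal ynone during the quench, or the Grignard addition to the hindered β-silyloxy amide may be incomplete. The fallback sets out from 11 and brings in the alkyne with the ketone already in place. 4-(Trimethylsilyl)but-3-yn-2-one is deprotonated with LiN(iPr)2 in THF at −78 °C to the lithium enolate of 4-(trimethylsilyl)but-3-yn-2-one F6, which adds to 11 to give the racemic β-hydroxy trimethylsilyl ynone F7. TESOTf and 2,6-lutidine in CH2Cl2 at −78 °C give its triethylsilyl ether F8. Mild C-desilylation with Na2B4O7·10H2O in aqueous MeOH/THF then returns to the route at 17.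

**Further compounds**

F1 | step 12 | (E)-3-[(dimethylamino)methylidene]-6-methylhept-5-en-2-one | CN(C)/C=C(\CC=C(C)C)C(C)=O
F2 | step 12 | potassium dienolate of F1 | CN(C)/C=C(\CC=C(C)C)C(=C)O[K]
F3 | step 12 | (E)-1-(dimethylamino)-2-(3-methylbut-2-en-1-yl)-3-(tert-butyldimethylsilyloxy)buta-1,3-diene | CN(C)/C=C(\CC=C(C)C)C(=C)O[Si](C)(C)C(C)(C)C
F4 | step 12 | aminocyclohexadiene cycloadduct of F3 and 17 (diastereomer mixture) | CN(C)C1C(CC=C(C)C)=C(O[Si](C)(C)C(C)(C)C)CC=C1C(=O)CC(O[Si](CC)(CC)CC)c1ccc(O[Si](C)(C)C(C)(C)C)c(CC=C(C)C)c1OC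
F5 | step 1 | (Z)-trimethyl[(6-methylhepta-2,5-dien-2-yl)oxy]silane | C/C(O[Si](C)(C)C)=C/CC=C(C)C
F6 | step 11 | lithium enolate of 4-(trimethylsilyl)but-3-yn-2-one | [Li]OC(=C)C#C[Si](C)(C)C
F7 | step 11 | racemic 5-[4-(tert-butyldimethylsilyloxy)-2-methoxy-3-(3-methylbut-2-en-1-yl)phenyl]-5-hydroxy-1-(trimethylsilyl)pent-1-yn-3-one | C[Si](C)(C)C#CC(=O)CC(O)c1ccc(O[Si](C)(C)C(C)(C)C)c(CC=C(C)C)c1OC
F8 | step 11 | racemic 5-[4-(tert-butyldimethylsilyloxy)-2-methoxy-3-(3-methylbut-2-en-1-yl)phenyl]-5-(triethylsilyloxy)-1-(trimethylsilyl)pent-1-yn-3-one | C[Si](C)(C)C#CC(=O)CC(O[Si](CC)(CC)CC)c1ccc(O[Si](C)(C)C(C)(C)C)c(CC=C(C)C)c1OC
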